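## Analysis of the target

The target consists of two 5,7-dioxygenated 2-aryl-4H-chromen-4-ones joined by one carbon–carbon bond. C3 of unit 1, the 2-(4-methoxyphenyl)chromone, is bonded to C6 of unit 2, the 2-(4-hydroxyphenyl)chromone. There is no stereocentre. The only possible stereochemical element is the C3–C6 axis, flanked by the C2 aryl group and C4=O on one side and by the C5 and C7 hydroxyls on the other, and the structure gives no descriptor for it.

Five phenols stand beside one aryl methyl ether, so the masking groups must come off under conditions that spare an anisole. Both pyranones open under nucleophilic base. A 6-substituted 5,7-dihydroxyflavone can also drift to its 8-substituted isomer in hot strong acid, so the late steps must be mild. The 6-connectivity has to be fixed by which oxygen is free when ring C of unit 2 closes.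

The hard part is the crowded inter-unit bond. It is easiest to carry from the start as the aryl–CH2 bond of an arylacetic acid and to build both pyranones around it.

The strategy rests on ring A of unit 1. Carbonyl carbon C4 sits on C4a and ring oxygen O1 sits on the adjacent C8a, in a ring oxygenated at C5 and C7. This vicinal acyl/oxygen pair is what a 3,5-dialkoxybenzyne leaves behind once it has taken up the two halves of a carboxyl group.

## Retrosynthetic reasoning

**31 to 30.** The five hydroxyls of 31 are traced back to the five benzyl ethers of 30.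
- The O–CH2Ph bonds are cut because they fall to hydrogen on palladium under neutral conditions.
- Those conditions touch neither the methyl ether nor the pyranones and give no opening for an acid-induced 6-to-8 drift.
- The forward step must clear all five groups, two of them peri to carbonyls, without saturating C2=C3 of unit 2.

**30 to 26 and 27.** Ring C of unit 2 is opened at O1–C2 and C2–C3, leading through diketone 29 and ester 28 to ortho-hydroxyacetophenone 26 and acid chloride 27.
- Cutting here leaves the crowded inter-unit bond untouched.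
- In 26 only the oxygen para to that bond is free, and both oxygens ortho to it are benzylated.
- Closure can therefore use only the oxygen that becomes O1, so the 6-linked isomer is the sole possible outcome.

**26 to 23.** The aryl–acetyl bond (C4–C4a of unit 2) is cut next, through iodide 24 to phenol 23.
- An acid-promoted acetylation or Fries shift would be shorter.
- Strong Lewis acids, however, strip benzyl ethers next to carbonyl groups. Loss of the benzyl group on the future C5 oxygen would free a second ortho oxygen and undo the regiochemical lock.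
- The bond is therefore made by neutral cross-coupling on 24.
- Iodination of 23 raises no site question. The two positions ortho to the free hydroxyl are equivalent, the para position carries unit 1, and this ring is by far the most electron-rich.

**23 to 18 and 19.** Ring C of unit 1 is opened at O1–C2 and C2–C3, leading through chromone 22, diketone 21 and ester 20 to deoxybenzoin 18 and acid chloride 19.
- The anisyl ring arrives with its methyl ether in place, so no late selective methylation is needed.
- The forward reaction must move an aroyl group onto a hindered benzylic carbon. It does so intramolecularly, which offsets the crowding.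
- The acid that closes the ring also releases the one acetal-protected oxygen, which saves a step.

**18 to 8 and 16.** This is the key disconnection.
- It cuts C4–C4a and C8a–O1 of unit 1 together, giving aryne 17 (released from silyl triflate 8) and arylacetic acid 16.
- A conventional acylation of a phloroglucinol ether with 16 would need Lewis or strong Brønsted acid, which is incompatible with four benzyl ethers and an acetal.
- The insertion runs under fluoride and places the acyl group between a benzyloxy and a hydroxyl group.
- It leaves free exactly the one oxygen needed for O1.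
- The forward step needs site-selective addition to an unsymmetrical aryne, and an acyl shift that beats protonation.

**8 to 1.** The C–Si and O–S bonds of 8 are cut back through carbamates 6 and 2 to phenol 1.
- The carbamate and the neighbouring benzyloxy group cooperate to direct metalation to the carbon between them.
- This carbon is the one that must carry silicon.
- The carbamate then leaves under mild amine conditions in the same flask as the triflation.

**16 to 9.** The carboxyl carbon of 16 is removed by one-carbon dehomologation through alcohol 14 and styrene 12 to aldehyde 11, and the ethers of 11 are traced through 10 to aldehyde 9.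
- In 9 the carbon substituent already sits between two equivalent oxygens.
- The para oxygen is distinguished by its acidity, so the protecting-group pattern follows from the substrate itself.

## Alternatives that were turned down

**Alternative 1:** The pyranone of unit 1 is cut at C4–C4a and O1–C2.
- Disconnection: ring A of unit 1 falls away as phloroglucinol (A2). Everything else remains as the α-aryl β-keto ester A3, with benzylated unit 2 on the carbon between an ethyl ester and the anisyl ketone.
- Forward key step: a Mentzer-type thermal condensation of A2 with A3, neat or under microwaves. It should give the tri-O-benzyl compound A1, one hydrogenolysis from the target.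
- In favour: this is the most convergent plan. A2 is symmetrical and needs no protection, and only three benzyl groups remain.
- Against, reactivity: the reacting ester sits on a carbon bearing an aroyl group and an aryl group with two ortho benzyloxy substituents. Acylation therefore needs temperatures at which aryl benzyl ethers migrate and the keto ester can lose its ester group.
- Against, selectivity: the opposite pairing, ring carbon on the ketone and hydroxyl on the ester, leads to an isomeric coumarin. Nothing in A3 forbids it.
- Against, supply: A3 presupposes a flavone with an acetic ester at C6, so the 6/8 problem must already be solved. It also needs aroylation at the same hindered carbon as in the chosen route.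
- Comparison: this alternative is stronger on convergence and protecting-group economy. The chosen route offers bond formation below 130 °C and no chromone/coumarin ambiguity, because carbon and oxygen are delivered to fixed neighbouring positions.

**Alternative 2:** Ring A of unit 2 is cut at C7–C8 and C5–C6.
- Disconnection: this gives the 2-methyl-4-pyranone ester A5 and the flavon-3-ylacetate A6.
- Forward key step: LiN(SiMe3)2 deprotonates the methyl group of A5 and the anion is acylated by A6. The new ketone enolate then closes onto the pyranone ester, and aromatisation gives A4 with free unit 2 hydroxyls.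
- In favour: the benzene ring grows around C6, so the linkage position cannot be wrong, and no selective phenol protection is needed in unit 2. On this point it is stronger than the chosen route.
- Against, acidity: the methylene of A6, activated by the ester and by the chromone, is more acidic than the vinylogous methyl group of A5. The electrophile would be enolised and switched off, or would self-condense.
- Against, side reactions: pyranone A5 is open to conjugate attack, and the second Claisen closure must form a bond at a carbon bearing a bulky flavonyl group.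
- Against, supply: both building blocks are unusual and need several steps each.
- Comparison: the chosen route secures the 6-linkage with an ordinary protecting-group pattern. It concentrates its risk in one early step on simple materials rather than in a late double condensation.

**Alternative 3:** The pyranone of unit 1 is cut at C2–C3 and O1–C2, as in the chosen route, but on deoxybenzoin A8, which already carries complete benzylated unit 2.
- Forward key step: O-aroylation with 19, base-induced acyl shift and cyclodehydration give the penta-O-benzyl compound A7, identical with 30.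
- In favour: the closure is the same reliable chemistry used here in steps 10 and 11. Placed last, it leaves only the hydrogenolysis, so its endgame is shorter.
- Against, supply: the plan does not solve the origin of A8. A flavon-6-ylacetic acid would have to acylate a phloroglucinol ether under acidic conditions that five benzyl ethers are unlikely to survive.
- Against, compatibility: the strong base of the acyl shift would act in the presence of the base-sensitive pyranone of unit 2.
- Comparison: the two plans are equal on the ring closure itself. The chosen strategy adds an acid-free entry to the deoxybenzoin and builds unit 2 only after the strongly basic step on the hindered carbon.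

Key step: step 9

Assumption: the C3–C6 axis between the units has no descriptor in the target. It is treated as configurationally undefined, and compounds 24 to 31 are taken as racemic about it should rotation be slow.

## Route

Step 1
Reactants: 1 3,5-bis(benzyloxy)phenol
Product: 2 3,5-bis(benzyloxy)phenyl N-isopropylcarbamate
Conditions: i-PrNCO (1.5 equiv), Et3N (0.2 equiv), CH2Cl2, rt
Reagents that add atoms: isopropyl isocyanate, CC(C)N=C=O
Why: Base-catalysed addition of a phenol to an isocyanate. The secondary carbamate directs lithiation once its nitrogen is silylated and later leaves under mild amine conditions.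

Step 2
Reactants: 2 3,5-bis(benzyloxy)phenyl N-isopropylcarbamate
Product: 6 3,5-bis(benzyloxy)-2-(trimethylsilyl)phenyl N-isopropylcarbamate, via N-silyl carbamate 3 (not isolated), via aryllithium 4 (not isolated), via doubly silylated carbamate 5 (not isolated)
Conditions: TBSOTf, TMEDA, Et2O, 0 °C to rt; n-BuLi, TMEDA, −78 °C; TMSCl, −78 °C to rt; aq. NaHSO4
Reagents that add atoms: chlorotrimethylsilane, C[Si](C)(C)Cl; TBSOTf, CC(C)(C)[Si](C)(C)OS(=O)(=O)C(F)(F)F (its silyl group is carried only by 3, 4 and 5); n-butyllithium, [Li]CCCC (its lithium is carried only by 4)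
Why: Directed ortho-metalation: N-silylation removes the acidic N–H, and the carbamate and the adjacent benzyloxy group together steer n-BuLi to the carbon between them (the two such positions are equivalent) rather than to the carbon between the two benzyloxy groups. At −78 °C ring lithiation should outrun benzylic deprotonation, and the acidic work-up removes only the N-silyl group.

Step 3
Reactants: 6 3,5-bis(benzyloxy)-2-(trimethylsilyl)phenyl N-isopropylcarbamate
Product: 8 3,5-bis(benzyloxy)-2-(trimethylsilyl)phenyl trifluoromethanesulfonate, via silylphenol 7 (not isolated)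
Conditions: Et2NH, DBU, MeCN, 40 °C; then PhNTf2, rt
Reagents that add atoms: N-phenylbis(trifluoromethanesulfonimide), O=S(=O)(N(c1ccccc1)S(=O)(=O)C(F)(F)F)C(F)(F)F
Why: E1cB cleavage of the N–H carbamate (the expelled isocyanate is trapped by Et2NH) followed by O-triflation of the phenoxide in the same flask. The electron-rich arylsilane 7, prone to protodesilylation, never meets acid or work-up.

Step 4
Reactants: 9 2,4,6-trihydroxybenzaldehyde
Product: 10 2,6-dihydroxy-4-(methoxymethoxy)benzaldehyde
Conditions: MOMCl (1.0 equiv), i-Pr2NEt (1.05 equiv), THF, 0 °C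
Reagents that add atoms: chloromethyl methyl ether, COCCl
Why: Williamson-type O-alkylation under acidity control: the hydroxyl para to the formyl group is the most acidic and is not hydrogen-bonded to it, so one equivalent of weak base and electrophile should react there first. Product 10 is less acidic than 9, which holds back a second alkylation.

Step 5
Reactants: 10 2,6-dihydroxy-4-(methoxymethoxy)benzaldehyde
Product: 11 2,6-bis(benzyloxy)-4-(methoxymethoxy)benzaldehyde
Conditions: BnBr (2.4 equiv), K2CO3, DMF, 60 °C
Reagents that add atoms: benzyl bromide, BrCc1ccccc1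
Why: Williamson ether synthesis: warm K2CO3 in DMF overcomes the hydrogen bonding of the two remaining hydroxyls, and the acetal and the aldehyde are inert to these conditions.

Step 6
Reactants: 11 2,6-bis(benzyloxy)-4-(methoxymethoxy)benzaldehyde
Product: 12 1,3-bis(benzyloxy)-2-ethenyl-5-(methoxymethoxy)benzene
Conditions: MePPh3Br, KOt-Bu, THF, 0 °C to rt
Reagents that add atoms: methyltriphenylphosphonium bromide, C[P+](c1ccccc1)(c1ccccc1)c1ccccc1.[Br-]
Why: Wittig methylenation is irreversible and tolerates an electron-rich, doubly ortho-substituted aldehyde that would add stabilised carbanions only reversibly. The conditions are basic, so the acetal is safe, and the acid-sensitive styrene should be purified on base-washed silica.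

Step 7
Reactants: 12 1,3-bis(benzyloxy)-2-ethenyl-5-(methoxymethoxy)benzene
Product: 14 2-[2,6-bis(benzyloxy)-4-(methoxymethoxy)phenyl]ethan-1-ol, via B-alkyl-9-BBN adduct 13 (not isolated)
Conditions: 9-BBN, THF, 0 °C to rt; NaOH, H2O2, 0 °C to rt
Reagents that add atoms: hydrogen peroxide, OO; 9-borabicyclo[3.3.1]nonane, B1C2CCCC1CCC2 (its boron is carried only by 13)
Why: Hydroboration–oxidation: the bulky borane places boron on the terminal carbon of the styrene, and alkaline peroxide exchanges it for hydroxyl without touching ethers or acetal.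

Step 8
Reactants: 14 2-[2,6-bis(benzyloxy)-4-(methoxymethoxy)phenyl]ethan-1-ol
Product: 16 [2,6-bis(benzyloxy)-4-(methoxymethoxy)phenyl]acetic acid, via arylacetaldehyde 15 (not isolated)
Conditions: TEMPO (0.2 equiv), PhI(OAc)2 (2.2 equiv), MeCN–H2O (1:1), rt
Reagents that add atoms: water, O
Why: Oxoammonium-mediated oxidation of a primary alcohol through aldehyde 15 and its hydrate to the acid. The chlorine-free terminal oxidant avoids halogenation of the trialkoxyarene, and the acetic acid released is too weak to open the acetal.

Step 9
Reactants: 8 3,5-bis(benzyloxy)-2-(trimethylsilyl)phenyl trifluoromethanesulfonate; 16 [2,6-bis(benzyloxy)-4-(methoxymethoxy)phenyl]acetic acid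
Product: 18 1-[2,4-bis(benzyloxy)-6-hydroxyphenyl]-2-[2,6-bis(benzyloxy)-4-(methoxymethoxy)phenyl]ethan-1-one, via aryne 17 (not isolated)
Conditions: 8 (1.5 equiv), CsF (4 equiv), THF (0.02 M), sealed tube, 125 °C
Reagents that add atoms: none
Why: Fluoride attacks the silicon of 8, triflate leaves, and aryne 17 is released slowly in the presence of the carboxylate of 16. The benzyloxy group beside the triple bond withdraws inductively and distorts the aryne, so the carboxylate oxygen adds to the remote aryne carbon (future C8a) and the charge develops on the carbon next to oxygen (future C4a). This aryl anion attacks the carbonyl of its own aryl ester, and the four-membered alkoxide so formed opens by C–O cleavage to the ortho-acylphenoxide, an anionic Fries-type O-to-C acyl shift. The closest known reaction type is the fluoride-induced insertion of arynes into the C–O bond of carboxylic acids, which gives ortho-hydroxyaryl ketones when run hot and dilute in THF. No ring stays closed and no stereocentre is formed. Two selectivities are needed: site selectivity on the unsymmetrical aryne, secured by the flanking benzyloxy group, and acyl shift ahead of protonation of the aryl anion, favoured by heat, dilution and excess CsF that keeps 16 as its salt. The product phenol is hydrogen-bonded to the new ketone, which should slow its own arylation by 17.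

Step 10
Reactants: 18 1-[2,4-bis(benzyloxy)-6-hydroxyphenyl]-2-[2,6-bis(benzyloxy)-4-(methoxymethoxy)phenyl]ethan-1-one; 19 4-methoxybenzoyl chloride
Product: 20 3,5-bis(benzyloxy)-2-{[2,6-bis(benzyloxy)-4-(methoxymethoxy)phenyl]acetyl}phenyl 4-methoxybenzoate
Conditions: 19 (1.3 equiv), Et3N, DMAP (0.1 equiv), CH2Cl2, 0 °C to rt
Reagents that add atoms: none
Why: DMAP-catalysed O-acylation: the acylpyridinium ion is reactive enough for the hydrogen-bonded phenol, the only free hydroxyl in 18.

Step 11
Reactants: 20 3,5-bis(benzyloxy)-2-{[2,6-bis(benzyloxy)-4-(methoxymethoxy)phenyl]acetyl}phenyl 4-methoxybenzoate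
Product: 23 5,7-bis(benzyloxy)-3-[2,6-bis(benzyloxy)-4-hydroxyphenyl]-2-(4-methoxyphenyl)-4H-chromen-4-one, via triaryl 1,3-diketone 21 (not isolated), via MOM-protected chromone 22 (not isolated)
Conditions: KOt-Bu (2.5 equiv), THF, 0 °C to rt; then HCl, MeOH–THF, 55 °C
Reagents that add atoms: none
Why: Baker–Venkataraman rearrangement: the deoxybenzoin enolate attacks the neighbouring aryl ester through a six-membered transition state, and formation of the stabilised diketone enolate drives the transfer despite the crowding. Acid then condenses the phenol on the anisyl ketone (6-exo addition, then dehydration) and cleaves the acetal, with methanol intercepting the formaldehyde unit before it can attack the electron-rich ring. The order of the two acid-induced events does not affect the outcome.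

Step 12
Reactants: 23 5,7-bis(benzyloxy)-3-[2,6-bis(benzyloxy)-4-hydroxyphenyl]-2-(4-methoxyphenyl)-4H-chromen-4-one
Product: 24 5,7-bis(benzyloxy)-3-[2,6-bis(benzyloxy)-4-hydroxy-3-iodophenyl]-2-(4-methoxyphenyl)-4H-chromen-4-one
Conditions: NIS (1.0 equiv), CH2Cl2, −20 to 0 °C, dark
Reagents that add atoms: N-iodosuccinimide, O=C1CCC(=O)N1I
Why: Electrophilic aromatic iodination without added acid reaches only the free-phenol ring, because ring A of unit 1 is deactivated by its carbonyl group. The two open positions are equivalent and the para position is blocked, so only over-iodination must be held back, by stoichiometry and low temperature.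

Step 13
Reactants: 24 5,7-bis(benzyloxy)-3-[2,6-bis(benzyloxy)-4-hydroxy-3-iodophenyl]-2-(4-methoxyphenyl)-4H-chromen-4-one
Product: 26 3-[3-acetyl-2,6-bis(benzyloxy)-4-hydroxyphenyl]-5,7-bis(benzyloxy)-2-(4-methoxyphenyl)-4H-chromen-4-one, via enol ether 25 (not isolated)
Conditions: Bu3SnC(OEt)=CH2 (1.5 equiv), PdCl2(PPh3)2 (5 mol %), 1,4-dioxane, 100 °C; then 1 M HCl, THF, rt
Reagents that add atoms: tributyl(1-ethoxyvinyl)stannane, CCCC[Sn](CCCC)(CCCC)C(=C)OCC; water, O
Why: Stille coupling with a masked acetyl anion: zerovalent palladium formed in situ inserts into the C–I bond, the ethoxyvinyl group is transferred from tin, and dilute acid hydrolyses enol ether 25 to the methyl ketone. The conditions are free of Lewis acid, so every benzyl ether, and with it the regiochemical lock on unit 2, is kept.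

Step 14
Reactants: 26 3-[3-acetyl-2,6-bis(benzyloxy)-4-hydroxyphenyl]-5,7-bis(benzyloxy)-2-(4-methoxyphenyl)-4H-chromen-4-one; 27 4-(benzyloxy)benzoyl chloride
Product: 28 2-acetyl-3,5-bis(benzyloxy)-4-[5,7-bis(benzyloxy)-2-(4-methoxyphenyl)-4-oxo-4H-chromen-3-yl]phenyl 4-(benzyloxy)benzoate
Conditions: 27 (1.3 equiv), Et3N, DMAP (0.1 equiv), CH2Cl2, rt
Reagents that add atoms: none
Why: DMAP-catalysed O-acylation of the single free, hydrogen-bonded phenol, as in step 10.

Step 15
Reactants: 28 2-acetyl-3,5-bis(benzyloxy)-4-[5,7-bis(benzyloxy)-2-(4-methoxyphenyl)-4-oxo-4H-chromen-3-yl]phenyl 4-(benzyloxy)benzoate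
Product: 30 5,7-bis(benzyloxy)-6-[5,7-bis(benzyloxy)-2-(4-methoxyphenyl)-4-oxo-4H-chromen-3-yl]-2-[4-(benzyloxy)phenyl]-4H-chromen-4-one, via 1,3-diketone 29 (not isolated)
Conditions: KOt-Bu (2.5 equiv), THF, 0 °C to rt; AcOH quench; p-TsOH·H2O (0.2 equiv), toluene, 80 °C
Reagents that add atoms: none
Why: Baker–Venkataraman rearrangement of the acetophenone enolate onto the adjacent ester, then acid-catalysed cyclodehydration of 29. The bulky non-nucleophilic base spares the fully substituted pyranone of unit 1, and only the oxygen para to the inter-unit bond is free, so only the 6-linked flavone can form.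

Step 16
Reactants: 30 5,7-bis(benzyloxy)-6-[5,7-bis(benzyloxy)-2-(4-methoxyphenyl)-4-oxo-4H-chromen-3-yl]-2-[4-(benzyloxy)phenyl]-4H-chromen-4-one
Product: 31 6-[5,7-dihydroxy-2-(4-methoxyphenyl)-4-oxo-4H-chromen-3-yl]-5,7-dihydroxy-2-(4-hydroxyphenyl)-4H-chromen-4-one
Conditions: H2 (1 atm), 10% Pd/C, THF–MeOH, rt
Reagents that add atoms: none
Why: Catalytic hydrogenolysis of five aryl benzyl ethers under neutral conditions. The methyl ether and the conjugated pyranone double bonds are not expected to react at atmospheric pressure, and the absence of acid rules out a Wessely–Moser-type drift.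

## Compound list

1 | 3,5-bis(benzyloxy)phenol | Oc1cc(OCc2ccccc2)cc(OCc2ccccc2)c1 | starting material
2 | 3,5-bis(benzyloxy)phenyl N-isopropylcarbamate | CC(C)NC(=O)Oc1cc(OCc2ccccc2)cc(OCc2ccccc2)c1 | intermediate
3 | 3,5-bis(benzyloxy)phenyl N-(tert-butyldimethylsilyl)-N-isopropylcarbamate | CC(C)N(C(=O)Oc1cc(OCc2ccccc2)cc(OCc2ccccc2)c1)[Si](C)(C)C(C)(C)C | intermediate
4 | 2-lithio derivative of 3 (lithium between the carbamate oxygen and a benzyloxy group) | [Li]c1c(OC(=O)N(C(C)C)[Si](C)(C)C(C)(C)C)cc(OCc2ccccc2)cc1OCc1ccccc1 | intermediate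
5 | 3,5-bis(benzyloxy)-2-(trimethylsilyl)phenyl N-(tert-butyldimethylsilyl)-N-isopropylcarbamate | CC(C)N(C(=O)Oc1cc(OCc2ccccc2)cc(OCc2ccccc2)c1[Si](C)(C)C)[Si](C)(C)C(C)(C)C | intermediate
6 | 3,5-bis(benzyloxy)-2-(trimethylsilyl)phenyl N-isopropylcarbamate | CC(C)NC(=O)Oc1cc(OCc2ccccc2)cc(OCc2ccccc2)c1[Si](C)(C)C | intermediate
7 | 3,5-bis(benzyloxy)-2-(trimethylsilyl)phenol | C[Si](C)(C)c1c(O)cc(OCc2ccccc2)cc1OCc1ccccc1 | intermediate
8 | 3,5-bis(benzyloxy)-2-(trimethylsilyl)phenyl trifluoromethanesulfonate | C[Si](C)(C)c1c(OS(=O)(=O)C(F)(F)F)cc(OCc2ccccc2)cc1OCc1ccccc1 | intermediate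
9 | 2,4,6-trihydroxybenzaldehyde | O=Cc1c(O)cc(O)cc1O | starting material
10 | 2,6-dihydroxy-4-(methoxymethoxy)benzaldehyde | COCOc1cc(O)c(C=O)c(O)c1 | intermediate
11 | 2,6-bis(benzyloxy)-4-(methoxymethoxy)benzaldehyde | COCOc1cc(OCc2ccccc2)c(C=O)c(OCc2ccccc2)c1 | intermediate
12 | 1,3-bis(benzyloxy)-2-ethenyl-5-(methoxymethoxy)benzene | COCOc1cc(OCc2ccccc2)c(C=C)c(OCc2ccccc2)c1 | intermediate
13 | 9-{2-[2,6-bis(benzyloxy)-4-(methoxymethoxy)phenyl]ethyl}-9-borabicyclo[3.3.1]nonane | COCOc1cc(OCc2ccccc2)c(CCB2C3CCCC2CCC3)c(OCc2ccccc2)c1 | intermediate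
14 | 2-[2,6-bis(benzyloxy)-4-(methoxymethoxy)phenyl]ethan-1-ol | COCOc1cc(OCc2ccccc2)c(CCO)c(OCc2ccccc2)c1 | intermediate
15 | [2,6-bis(benzyloxy)-4-(methoxymethoxy)phenyl]acetaldehyde | COCOc1cc(OCc2ccccc2)c(CC=O)c(OCc2ccccc2)c1 | intermediate
16 | [2,6-bis(benzyloxy)-4-(methoxymethoxy)phenyl]acetic acid | COCOc1cc(OCc2ccccc2)c(CC(=O)O)c(OCc2ccccc2)c1 | intermediate
17 | 3,5-bis(benzyloxy)benzyne (1,3-bis(benzyloxy)-4,5-didehydrobenzene) | C1#CC(OCc2ccccc2)=CC(OCc2ccccc2)=C1 | intermediate
18 | 1-[2,4-bis(benzyloxy)-6-hydroxyphenyl]-2-[2,6-bis(benzyloxy)-4-(methoxymethoxy)phenyl]ethan-1-one | COCOc1cc(OCc2ccccc2)c(CC(=O)c2c(O)cc(OCc3ccccc3)cc2OCc2ccccc2)c(OCc2ccccc2)c1 | intermediate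
19 | 4-methoxybenzoyl chloride | COc1ccc(C(=O)Cl)cc1 | starting material
20 | 3,5-bis(benzyloxy)-2-{[2,6-bis(benzyloxy)-4-(methoxymethoxy)phenyl]acetyl}phenyl 4-methoxybenzoate | COCOc1cc(OCc2ccccc2)c(CC(=O)c2c(OC(=O)c3ccc(OC)cc3)cc(OCc3ccccc3)cc2OCc2ccccc2)c(OCc2ccccc2)c1 | intermediate
21 | 1-[2,4-bis(benzyloxy)-6-hydroxyphenyl]-2-[2,6-bis(benzyloxy)-4-(methoxymethoxy)phenyl]-3-(4-methoxyphenyl)propane-1,3-dione (methine centre configurationally labile) | COCOc1cc(OCc2ccccc2)c(C(C(=O)c2ccc(OC)cc2)C(=O)c2c(O)cc(OCc3ccccc3)cc2OCc2ccccc2)c(OCc2ccccc2)c1 | intermediate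
22 | 5,7-bis(benzyloxy)-3-[2,6-bis(benzyloxy)-4-(methoxymethoxy)phenyl]-2-(4-methoxyphenyl)-4H-chromen-4-one | COCOc1cc(OCc2ccccc2)c(-c2c(-c3ccc(OC)cc3)oc3cc(OCc4ccccc4)cc(OCc4ccccc4)c3c2=O)c(OCc2ccccc2)c1 | intermediate
23 | 5,7-bis(benzyloxy)-3-[2,6-bis(benzyloxy)-4-hydroxyphenyl]-2-(4-methoxyphenyl)-4H-chromen-4-one | COc1ccc(-c2oc3cc(OCc4ccccc4)cc(OCc4ccccc4)c3c(=O)c2-c2c(OCc3ccccc3)cc(O)cc2OCc2ccccc2)cc1 | intermediate
24 | 5,7-bis(benzyloxy)-3-[2,6-bis(benzyloxy)-4-hydroxy-3-iodophenyl]-2-(4-methoxyphenyl)-4H-chromen-4-one | COc1ccc(-c2oc3cc(OCc4ccccc4)cc(OCc4ccccc4)c3c(=O)c2-c2c(OCc3ccccc3)cc(O)c(I)c2OCc2ccccc2)cc1 | intermediate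
25 | 5,7-bis(benzyloxy)-3-[2,6-bis(benzyloxy)-3-(1-ethoxyethenyl)-4-hydroxyphenyl]-2-(4-methoxyphenyl)-4H-chromen-4-one | COc1ccc(-c2oc3cc(OCc4ccccc4)cc(OCc4ccccc4)c3c(=O)c2-c2c(OCc3ccccc3)cc(O)c(C(=C)OCC)c2OCc2ccccc2)cc1 | intermediate
26 | 3-[3-acetyl-2,6-bis(benzyloxy)-4-hydroxyphenyl]-5,7-bis(benzyloxy)-2-(4-methoxyphenyl)-4H-chromen-4-one | COc1ccc(-c2oc3cc(OCc4ccccc4)cc(OCc4ccccc4)c3c(=O)c2-c2c(OCc3ccccc3)cc(O)c(C(C)=O)c2OCc2ccccc2)cc1 | intermediate
27 | 4-(benzyloxy)benzoyl chloride | O=C(Cl)c1ccc(OCc2ccccc2)cc1 | starting material
28 | 2-acetyl-3,5-bis(benzyloxy)-4-[5,7-bis(benzyloxy)-2-(4-methoxyphenyl)-4-oxo-4H-chromen-3-yl]phenyl 4-(benzyloxy)benzoate | COc1ccc(-c2oc3cc(OCc4ccccc4)cc(OCc4ccccc4)c3c(=O)c2-c2c(OCc3ccccc3)cc(OC(=O)c3ccc(OCc4ccccc4)cc3)c(C(C)=O)c2OCc2ccccc2)cc1 | intermediate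
29 | 5,7-bis(benzyloxy)-3-(2,6-bis(benzyloxy)-3-{3-[4-(benzyloxy)phenyl]-3-oxopropanoyl}-4-hydroxyphenyl)-2-(4-methoxyphenyl)-4H-chromen-4-one | COc1ccc(-c2oc3cc(OCc4ccccc4)cc(OCc4ccccc4)c3c(=O)c2-c2c(OCc3ccccc3)cc(O)c(C(=O)CC(=O)c3ccc(OCc4ccccc4)cc3)c2OCc2ccccc2)cc1 | intermediate
30 | 5,7-bis(benzyloxy)-6-[5,7-bis(benzyloxy)-2-(4-methoxyphenyl)-4-oxo-4H-chromen-3-yl]-2-[4-(benzyloxy)phenyl]-4H-chromen-4-one | COc1ccc(-c2oc3cc(OCc4ccccc4)cc(OCc4ccccc4)c3c(=O)c2-c2c(OCc3ccccc3)cc3oc(-c4ccc(OCc5ccccc5)cc4)cc(=O)c3c2OCc2ccccc2)cc1 | intermediate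
31 | 6-[5,7-dihydroxy-2-(4-methoxyphenyl)-4-oxo-4H-chromen-3-yl]-5,7-dihydroxy-2-(4-hydroxyphenyl)-4H-chromen-4-one | COc1ccc(-c2oc3cc(O)cc(O)c3c(=O)c2-c2c(O)cc3oc(-c4ccc(O)cc4)cc(=O)c3c2O)cc1 | target

## Step count and least certain steps

Total step count: 16 steps.
- Steps 1–3 make the aryne precursor.
- Steps 4–8 make the acid.
- Steps 9–16 run from the union to the target.

Longest linear sequence: 13 steps, from 9 through steps 4–16 to 31.

**Step 9 (key step).**
- Main risk: the aryl anion is protonated before the acyl shift. The proton could come from free acid, from bifluoride, or internally from the activated methylene of the arylacetate through a six-membered transition state. The reaction would then stop at simple O-arylation.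
- Second risk: surplus aryne arylates the product at its phenoxide oxygen or at its acidic methylene.
- Fallback: it sets out from 16 and 2 and returns at 18. The C4–C4a bond is made by acyl substitution on a preformed aryl anion whose oxygen is already in place.
- Acid 16 is condensed with N,O-dimethylhydroxylamine (carbodiimide activation) to the Weinreb amide 2-[2,6-bis(benzyloxy)-4-(methoxymethoxy)phenyl]-N-methoxy-N-methylacetamide F1.
- Aryllithium 4, generated from 2 exactly as in step 2, is quenched with F1 instead of the chlorosilane. Acidic work-up, which also strips the N-silyl group, should give the keto carbamate 3,5-bis(benzyloxy)-2-{[2,6-bis(benzyloxy)-4-(methoxymethoxy)phenyl]acetyl}phenyl N-isopropylcarbamate F2.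
- Et2NH and DBU in MeCN, as in step 3, then release 18.

**Step 4.**
- Risk: only one of the two ortho hydroxyls can be hydrogen-bonded to the formyl group at a time. Alkylation at an ortho oxygen and double alkylation may therefore compete with the desired para alkylation.
- Fallback: it sets out from 1 and returns at 11. The protecting-group pattern is taken from a phenol that is already differentiated.
- Vilsmeier–Haack formylation of 1 (POCl3, DMF, then aqueous NaOAc) should attack mainly para to the free hydroxyl. This gives 2,6-bis(benzyloxy)-4-hydroxybenzaldehyde F3, which is separated from its ortho isomer and converted into 11 with MOMCl and i-Pr2NEt.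

**Step 2.**
- Risk: benzylic deprotonation followed by Wittig rearrangement, or lithiation between the two benzyloxy groups, may compete with the desired ring lithiation.
- Fallback: it sets out from 1 and returns at 8. It replaces deprotonation by halogen–metal exchange, which is much faster than any C–H lithiation.
- NBS in CH2Cl2 at low temperature should brominate next to the hydroxyl to give 2-bromo-3,5-bis(benzyloxy)phenol F4.
- Hexamethyldisilazane converts F4 into [2-bromo-3,5-bis(benzyloxy)phenoxy]trimethylsilane F5.
- n-BuLi at −78 °C triggers exchange and a retro-Brook O-to-C silyl shift to the phenoxide of 7, which is trapped with Tf2O as 8.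

**Step 11.**
- Risk: acyl transfer to the crowded benzylic carbon may be slow, so that ester cleavage back to the phenol takes over.
- Risk: retro-Claisen cleavage of the diketone, or loss of the peri benzyl ether, may occur in the acidic stage.
- Fallback: it sets out from 18 and returns at 22, which the acidic methanol of step 11 converts into 23. It brings in the anisyl carbon at the aldehyde oxidation level.
- Piperidine-catalysed condensation of 18 with 4-methoxybenzaldehyde and oxa-Michael closure should give 5,7-bis(benzyloxy)-3-[2,6-bis(benzyloxy)-4-(methoxymethoxy)phenyl]-2-(4-methoxyphenyl)chroman-4-one F6 as a diastereomer mixture.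
- Dehydrogenation with DDQ in dioxane erases both centres of F6 and gives 22.

**Step 13.**
- Risk: oxidative addition and transmetalation at an iodide flanked by two oxygen substituents may be sluggish, and protodeiodination may then win.
- Fallback: it sets out from 24 and returns at 30, bypassing 26 and 28.
- It is a carbonylative alkynylation–annulation with 1-(benzyloxy)-4-ethynylbenzene under CO (1 atm), PdCl2(PPh3)2 and Et2NH.
- It should pass through the ynone 5,7-bis(benzyloxy)-3-(2,6-bis(benzyloxy)-3-{3-[4-(benzyloxy)phenyl]prop-2-ynoyl}-4-hydroxyphenyl)-2-(4-methoxyphenyl)-4H-chromen-4-one F7.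
- The amine-mediated 6-endo closure of F7 gives the flavone.

## Further compounds

F1 | step 9 | 2-[2,6-bis(benzyloxy)-4-(methoxymethoxy)phenyl]-N-methoxy-N-methylacetamide | COCOc1cc(OCc2ccccc2)c(CC(=O)N(C)OC)c(OCc2ccccc2)c1
F2 | step 9 | 3,5-bis(benzyloxy)-2-{[2,6-bis(benzyloxy)-4-(methoxymethoxy)phenyl]acetyl}phenyl N-isopropylcarbamate | COCOc1cc(OCc2ccccc2)c(CC(=O)c2c(OC(=O)NC(C)C)cc(OCc3ccccc3)cc2OCc2ccccc2)c(OCc2ccccc2)c1
F3 | step 4 | 2,6-bis(benzyloxy)-4-hydroxybenzaldehyde | O=Cc1c(OCc2ccccc2)cc(O)cc1OCc1ccccc1
F4 | step 2 | 2-bromo-3,5-bis(benzyloxy)phenol | Oc1cc(OCc2ccccc2)cc(OCc2ccccc2)c1Br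
F5 | step 2 | [2-bromo-3,5-bis(benzyloxy)phenoxy]trimethylsilane | C[Si](C)(C)Oc1cc(OCc2ccccc2)cc(OCc2ccccc2)c1Br
F6 | step 11 | 5,7-bis(benzyloxy)-3-[2,6-bis(benzyloxy)-4-(methoxymethoxy)phenyl]-2-(4-methoxyphenyl)chroman-4-one (racemic diastereomer mixture, both centres erased in the next operation) | COCOc1cc(OCc2ccccc2)c(C2C(=O)c3c(OCc4ccccc4)cc(OCc4ccccc4)cc3OC2c2ccc(OC)cc2)c(OCc2ccccc2)c1
F7 | step 13 | 5,7-bis(benzyloxy)-3-(2,6-bis(benzyloxy)-3-{3-[4-(benzyloxy)phenyl]prop-2-ynoyl}-4-hydroxyphenyl)-2-(4-methoxyphenyl)-4H-chromen-4-one | COc1ccc(-c2oc3cc(OCc4ccccc4)cc(OCc4ccccc4)c3c(=O)c2-c2c(OCc3ccccc3)cc(O)c(C(=O)C#Cc3ccc(OCc4ccccc4)cc3)c2OCc2ccccc2)cc1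
A1 | alternative 1 | 5,7-bis(benzyloxy)-2-[4-(benzyloxy)phenyl]-6-[5,7-dihydroxy-2-(4-methoxyphenyl)-4-oxo-4H-chromen-3-yl]-4H-chromen-4-one | COc1ccc(-c2oc3cc(O)cc(O)c3c(=O)c2-c2c(OCc3ccccc3)cc3oc(-c4ccc(OCc5ccccc5)cc4)cc(=O)c3c2OCc2ccccc2)cc1
A2 | alternative 1 | phloroglucinol | Oc1cc(O)cc(O)c1
A3 | alternative 1 | ethyl 2-{5,7-bis(benzyloxy)-2-[4-(benzyloxy)phenyl]-4-oxo-4H-chromen-6-yl}-3-(4-methoxyphenyl)-3-oxopropanoate | CCOC(=O)C(C(=O)c1ccc(OC)cc1)c1c(OCc2ccccc2)cc2oc(-c3ccc(OCc4ccccc4)cc3)cc(=O)c2c1OCc1ccccc1
A4 | alternative 2 | 6-[5,7-bis(benzyloxy)-2-(4-methoxyphenyl)-4-oxo-4H-chromen-3-yl]-2-[4-(benzyloxy)phenyl]-5,7-dihydroxy-4H-chromen-4-one | COc1ccc(-c2oc3cc(OCc4ccccc4)cc(OCc4ccccc4)c3c(=O)c2-c2c(O)cc3oc(-c4ccc(OCc5ccccc5)cc4)cc(=O)c3c2O)cc1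
A5 | alternative 2 | methyl 6-[4-(benzyloxy)phenyl]-2-methyl-4-oxo-4H-pyran-3-carboxylate | COC(=O)c1c(C)oc(-c2ccc(OCc3ccccc3)cc2)cc1=O
A6 | alternative 2 | methyl [5,7-bis(benzyloxy)-2-(4-methoxyphenyl)-4-oxo-4H-chromen-3-yl]acetate | COC(=O)Cc1c(-c2ccc(OC)cc2)oc2cc(OCc3ccccc3)cc(OCc3ccccc3)c2c1=O
A7 | alternative 3 | 5,7-bis(benzyloxy)-6-[5,7-bis(benzyloxy)-2-(4-methoxyphenyl)-4-oxo-4H-chromen-3-yl]-2-[4-(benzyloxy)phenyl]-4H-chromen-4-one (identical with 30) | COc1ccc(-c2oc3cc(OCc4ccccc4)cc(OCc4ccccc4)c3c(=O)c2-c2c(OCc3ccccc3)cc3oc(-c4ccc(OCc5ccccc5)cc4)cc(=O)c3c2OCc2ccccc2)cc1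
A8 | alternative 3 | 5,7-bis(benzyloxy)-6-{2-[2,4-bis(benzyloxy)-6-hydroxyphenyl]-2-oxoethyl}-2-[4-(benzyloxy)phenyl]-4H-chromen-4-one | O=C(Cc1c(OCc2ccccc2)cc2oc(-c3ccc(OCc4ccccc4)cc3)cc(=O)c2c1OCc1ccccc1)c1c(O)cc(OCc2ccccc2)cc1OCc1ccccc1
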